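**Plan**
Cuts: the two O–benzyl bonds are put back first. Then the two aryl–pentyl bonds are cut in one operation: C6–pentyl on ring B (the hydroxy acid ring) and C6'–pentyl on ring A (the dimethoxybenzoyl ring). The depside C(=O)–O bond is cut last.
Enabling feature: in each ring the unbranched pentyl chain sits on the carbon next to the carboxyl-bearing carbon and meta to both ring oxygens. Rings A and B therefore share one substitution pattern, and both trace back to 2-bromo-4,6-dimethoxybenzoic acid.
Forward: no ring is built. Both benzene rings come from 1-bromo-3,5-dimethoxybenzene, which is formylated and oxidised, and one portion of the acid is demethylated and benzyl-esterified.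
The halves are joined at the ring B hydroxyl para to the ester and the remaining phenol is benzylated. Both chains are then added with pentylzinc bromide, and hydrogenolysis frees the phenol and the acid.
Stereochemistry: the target has no stereocentre and no configured double bond, so nothing has to be set.

Key step: step 8

Remark: in steps 3, 8 and 9 two like groups react in the same flask in no fixed order, so each of these steps is written as one transformation of both groups.

Step 1
Reactants: 1 1-bromo-3,5-dimethoxybenzene
Product: 3 2-bromo-4,6-dimethoxybenzaldehyde, via aryl iminium chloride 2 (not isolated)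
Conditions: POCl3, DMF, 0 → 90 °C; then ice/H2O
Reagents that add atoms: N,N-dimethylformamide, CN(C)C=O (formyl carbon); water, O (carbonyl oxygen); phosphoryl chloride, O=P(Cl)(Cl)Cl (chloride counter-ion of 2 only)
Why: Vilsmeier–Haack formylation: the chloroiminium ion formed from DMF and POCl3 attacks the ring carbon that is para to one methoxy group and ortho to the other, the usual site for 5-substituted resorcinol dimethyl ethers, and water then hydrolyses iminium salt 2 to the aldehyde.

Step 2
Reactants: 3 2-bromo-4,6-dimethoxybenzaldehyde
Product: 4 2-bromo-4,6-dimethoxybenzoic acid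
Conditions: NaClO2, NaH2PO4, 2-methyl-2-butene (excess), t-BuOH/THF/H2O, rt
Reagents that add atoms: sodium chlorite, [Na+].[O-]Cl=O
Why: Pinnick oxidation: chlorous acid adds to the aldehyde and fragments to the acid, while excess 2-methyl-2-butene removes the hypochlorous acid that could otherwise chlorinate the activated ring, and the aryl bromide and methyl ethers are inert.

Step 3
Reactants: 4 2-bromo-4,6-dimethoxybenzoic acid (one portion)
Product: 5 2-bromo-4,6-dihydroxybenzoic acid
Conditions: BBr3 (4 equiv), CH2Cl2, −78 °C → rt; then H2O, 0 °C
Reagents that add atoms: none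
Why: Lewis-acid ether cleavage with BBr3: boron binds each methoxy oxygen and bromide removes the methyl group by SN2 attack, the C–Br bond and the carboxyl group are left alone, and a cold quench without heating keeps the decarboxylation-prone dihydroxy acid intact.

Step 4
Reactants: 5 2-bromo-4,6-dihydroxybenzoic acid; 6 benzyl bromide
Product: 7 benzyl 2-bromo-4,6-dihydroxybenzoate
Conditions: BnBr (1.0 equiv), KHCO3, DMF, rt
Reagents that add atoms: benzyl bromide 6, BrCc1ccccc1
Why: Carboxylate O-alkylation (SN2): hydrogen carbonate is strong enough to ionise only the carboxylic acid, so one equivalent of 6 esterifies it and leaves both phenols free, as is routine for orsellinic-type acids.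

Step 5
Reactants: 4 2-bromo-4,6-dimethoxybenzoic acid (second portion); 7 benzyl 2-bromo-4,6-dihydroxybenzoate
Product: 9 benzyl 2-bromo-4-[(2-bromo-4,6-dimethoxybenzoyl)oxy]-6-hydroxybenzoate, via trifluoroacetic mixed anhydride 8 (not isolated)
Conditions: (CF3CO)2O, toluene, rt
Reagents that add atoms: trifluoroacetic anhydride, O=C(OC(=O)C(F)(F)F)C(F)(F)F (its atoms stay only in intermediate 8)
Why: Trifluoroacetic anhydride depside esterification: mixed anhydride 8 ionises towards an acylium ion stabilised by the ortho and para methoxy groups, which gets round the di-ortho hindrance, and it is taken by the hydroxyl of 7 para to the ester because the ortho hydroxyl is locked in a hydrogen bond to the ester carbonyl.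

Step 6
Reactants: 9 benzyl 2-bromo-4-[(2-bromo-4,6-dimethoxybenzoyl)oxy]-6-hydroxybenzoate; 6 benzyl bromide
Product: 10 benzyl 2-(benzyloxy)-6-bromo-4-[(2-bromo-4,6-dimethoxybenzoyl)oxy]benzoate
Conditions: BnBr, K2CO3, DMF, rt
Reagents that add atoms: benzyl bromide 6, BrCc1ccccc1
Why: Williamson ether synthesis: carbonate frees the last phenol for SN2 attack on 6, and the depside carbonyl, flanked by bromine and methoxy, is shielded well enough to survive this mild base at room temperature.

Step 7
Reactants: 11 1-bromopentane
Product: 12 pentylzinc bromide (titrated THF solution)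
Conditions: Zn dust, LiCl, cat. BrCH2CH2Br/Me3SiCl, THF, 50 °C
Reagents that add atoms: zinc, [Zn]
Why: Direct insertion of zinc metal into a primary alkyl bromide, with LiCl carrying the organozinc off the metal surface into solution, gives a reagent that is used as its THF solution.

Step 8
Reactants: 10 benzyl 2-(benzyloxy)-6-bromo-4-[(2-bromo-4,6-dimethoxybenzoyl)oxy]benzoate; 12 pentylzinc bromide
Product: 13 benzyl 2-(benzyloxy)-4-[(2,4-dimethoxy-6-pentylbenzoyl)oxy]-6-pentylbenzoate
Conditions: 12 (4 equiv), Pd(OAc)2 (5 mol %), SPhos (10 mol %), THF, rt → 50 °C; then aq NH4Cl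
Reagents that add atoms: pentylzinc bromide 12, CCCCC[Zn]Br
Why: Pd(OAc)2 is reduced in situ by 12 to zerovalent palladium, which as its mono-SPhos complex (SPhos = 2-dicyclohexylphosphino-2',6'-dimethoxybiphenyl) inserts into each C–Br bond; both bromine-bearing carbons lie ortho to an ester carbonyl and meta to the two ring oxygens, so they receive no resonance donation and oxidative addition should be ready despite the oxygenated rings. Transmetalation from 12 gives an aryl(pentyl) complex of divalent palladium, and reductive elimination forms the C6–pentyl bond of ring B and the C6'–pentyl bond of ring A, one catalytic cycle per bond. The closest known reaction type is the Negishi sp2–sp3 coupling of ortho-substituted, ester-bearing aryl bromides with primary alkylzinc halides under palladium and dialkylbiarylphosphine catalysis, here simply run twice on one molecule. No ring closes and no stereocentre is created. The step needs chemoselectivity for two C–Br bonds over three ester carbonyls and two benzylic C–O bonds, which the low nucleophilicity of an alkylzinc halide, the di-ortho shielding of the depside carbonyl and the mild temperature should secure. It also needs C–C bond formation to outrun β-hydride loss and full conversion at both crowded sites, for which the bulky electron-rich ligand and a twofold excess of 12 per bromide are used.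

Step 9
Reactants: 13 benzyl 2-(benzyloxy)-4-[(2,4-dimethoxy-6-pentylbenzoyl)oxy]-6-pentylbenzoate
Product: 14 4-[(2,4-dimethoxy-6-pentylbenzoyl)oxy]-2-hydroxy-6-pentylbenzoic acid (target)
Conditions: H2 (1 atm), Pd/C, EtOAc, rt
Reagents that add atoms: none
Why: Catalytic hydrogenolysis: both benzylic C–O bonds are cleaved over palladium at room temperature, whereas the aryl ester link, the methyl ethers and the arene rings are untouched and the neutral medium spares the decarboxylation-prone salicylic acid.

**Compound list**
1 | 1-bromo-3,5-dimethoxybenzene | COc1cc(Br)cc(OC)c1 | starting material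
2 | N-[(2-bromo-4,6-dimethoxyphenyl)methylidene]-N-methylmethanaminium chloride | COc1cc(Br)c(C=[N+](C)C)c(OC)c1.[Cl-] | intermediate
3 | 2-bromo-4,6-dimethoxybenzaldehyde | COc1cc(Br)c(C=O)c(OC)c1 | intermediate
4 | 2-bromo-4,6-dimethoxybenzoic acid | COc1cc(Br)c(C(=O)O)c(OC)c1 | intermediate
5 | 2-bromo-4,6-dihydroxybenzoic acid | Oc1cc(Br)c(C(=O)O)c(O)c1 | intermediate
6 | benzyl bromide | BrCc1ccccc1 | starting material
7 | benzyl 2-bromo-4,6-dihydroxybenzoate | Oc1cc(Br)c(C(=O)OCc2ccccc2)c(O)c1 | intermediate
8 | 2-bromo-4,6-dimethoxybenzoic trifluoroacetic anhydride | COc1cc(Br)c(C(=O)OC(=O)C(F)(F)F)c(OC)c1 | intermediate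
9 | benzyl 2-bromo-4-[(2-bromo-4,6-dimethoxybenzoyl)oxy]-6-hydroxybenzoate | COc1cc(OC)c(C(=O)Oc2cc(Br)c(C(=O)OCc3ccccc3)c(O)c2)c(Br)c1 | intermediate
10 | benzyl 2-(benzyloxy)-6-bromo-4-[(2-bromo-4,6-dimethoxybenzoyl)oxy]benzoate | COc1cc(OC)c(C(=O)Oc2cc(Br)c(C(=O)OCc3ccccc3)c(OCc3ccccc3)c2)c(Br)c1 | intermediate
11 | 1-bromopentane | CCCCCBr | starting material
12 | pentylzinc bromide | CCCCC[Zn]Br | intermediate
13 | benzyl 2-(benzyloxy)-4-[(2,4-dimethoxy-6-pentylbenzoyl)oxy]-6-pentylbenzoate | CCCCCc1cc(OC(=O)c2c(CCCCC)cc(OC)cc2OC)cc(OCc2ccccc2)c1C(=O)OCc1ccccc1 | intermediate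
14 | 4-[(2,4-dimethoxy-6-pentylbenzoyl)oxy]-2-hydroxy-6-pentylbenzoic acid | CCCCCc1cc(OC(=O)c2c(CCCCC)cc(OC)cc2OC)cc(O)c1C(=O)O | target

Total step count: 9 (eight in the main line plus the preparation of 12).
Longest linear sequence: 8 steps (1 → 3 → 4 → 5 → 7 → 9 → 10 → 13 → 14).

**Steps most likely to fail**

Step 8. The second coupling may stall at a crowded, doubly flanked site. Loss of a β-hydrogen from the pentyl–palladium species may also lead to hydrodebromination, so that conversion at both positions stays incomplete. The fallback sets out from 10 and replaces the sp3 nucleophile with a slim sp nucleophile that cannot undergo β-hydride loss. A twofold Sonogashira coupling with pent-1-yne (PdCl2(PPh3)2, CuI, Et3N, THF, 60 °C) should give benzyl 2-(benzyloxy)-4-{[2,4-dimethoxy-6-(pent-1-yn-1-yl)benzoyl]oxy}-6-(pent-1-yn-1-yl)benzoate F1. Hydrogenation over Pd/C in EtOAc would then saturate both triple bonds and remove both benzyl groups in one flask, so the route is rejoined at target 14.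

Step 3. Loss of CO2 from the very electron-rich dihydroxy acid during the acidic quench may erode the supply of ring B. Sluggish cleavage of the methoxy group para to the carboxyl group would have the same effect. The fallback sets out from aldehyde 3 and carries ring B at the aldehyde oxidation level, which cannot decarboxylate.
- BBr3 in CH2Cl2 should give 2-bromo-4,6-dihydroxybenzaldehyde F2.
- Coupling with acid 4 through the same mixed anhydride 8 (trifluoroacetic anhydride, toluene) should acylate the hydroxyl para to the formyl group, the ortho one being hydrogen-bonded. This should give 3-bromo-4-formyl-5-hydroxyphenyl 2-bromo-4,6-dimethoxybenzoate F3.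
- Benzylation with 6 and K2CO3 should give 3-(benzyloxy)-5-bromo-4-formylphenyl 2-bromo-4,6-dimethoxybenzoate F4.
- Pinnick oxidation should give 2-(benzyloxy)-6-bromo-4-[(2-bromo-4,6-dimethoxybenzoyl)oxy]benzoic acid F5.
- Esterification with 6 and KHCO3 in DMF rejoins the route at 10.

Step 6. Alkylation of the hydrogen-bonded, doubly flanked phenol may be slow enough for base-induced cleavage or migration of the activated aryl ester to compete. The fallback sets out from 9 and drops the ether altogether. Negishi couplings under Pd(OAc)2 and SPhos tolerate free phenols, because cross-coupling is faster than protonolysis of the alkylzinc halide. Compound 9 would therefore be treated directly with a larger excess of 12 under the conditions of step 8 to give benzyl 4-[(2,4-dimethoxy-6-pentylbenzoyl)oxy]-2-hydroxy-6-pentylbenzoate F6. Hydrogenolysis of its single benzyl ester over Pd/C returns to 14.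

**Further compounds**
F1 | step 8 | benzyl 2-(benzyloxy)-4-{[2,4-dimethoxy-6-(pent-1-yn-1-yl)benzoyl]oxy}-6-(pent-1-yn-1-yl)benzoate | CCCC#Cc1cc(OC(=O)c2c(C#CCCC)cc(OC)cc2OC)cc(OCc2ccccc2)c1C(=O)OCc1ccccc1
F2 | step 3 | 2-bromo-4,6-dihydroxybenzaldehyde | Oc1cc(Br)c(C=O)c(O)c1
F3 | step 3 | 3-bromo-4-formyl-5-hydroxyphenyl 2-bromo-4,6-dimethoxybenzoate | COc1cc(OC)c(C(=O)Oc2cc(Br)c(C=O)c(O)c2)c(Br)c1
F4 | step 3 | 3-(benzyloxy)-5-bromo-4-formylphenyl 2-bromo-4,6-dimethoxybenzoate | COc1cc(OC)c(C(=O)Oc2cc(Br)c(C=O)c(OCc3ccccc3)c2)c(Br)c1
F5 | step 3 | 2-(benzyloxy)-6-bromo-4-[(2-bromo-4,6-dimethoxybenzoyl)oxy]benzoic acid | COc1cc(OC)c(C(=O)Oc2cc(Br)c(C(=O)O)c(OCc3ccccc3)c2)c(Br)c1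
F6 | step 6 | benzyl 4-[(2,4-dimethoxy-6-pentylbenzoyl)oxy]-2-hydroxy-6-pentylbenzoate | CCCCCc1cc(OC(=O)c2c(CCCCC)cc(OC)cc2OC)cc(O)c1C(=O)OCc1ccccc1
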